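**Retrosynthetic overview**
1. The target is a benzene-1,3-diol ring carrying at C5 an unbranched C17 chain (C1' benzylic, C16' the ketone carbonyl, C17' the methyl group). The last step is double O-demethylation of the 3,5-dimethoxyarene.
2. Key disconnection: the C11'–C12' CH2–CH2 bond, formed by a Ni-electrocatalytic doubly decarboxylative C(sp3)–C(sp3) coupling of the N-hydroxyphthalimide esters of 12-(3,5-dimethoxyphenyl)dodecanoic acid and commercial 6-oxoheptanoic acid.
3. Enabling feature: C11' and C12' are plain methylenes inside the stereocentre-free (CH2)15 tether. C11' lies ten CH2 groups from the benzene ring and C12' three CH2 groups (C13'–C15') from the C16' carbonyl, so each is an unstabilised primary radical whose parent is a simple carboxylic acid, and arene and ketone are spectators.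
4. The C12 aryl acid comes from a Wittig reaction of 3,5-dimethoxybenzaldehyde with the ylide from 11-bromoundecanoic acid and PPh3, followed by hydrogenation.
5. Ring formation: none; the only ring (the benzene ring) is bought with both oxygen atoms in place.

Key step: step 6

Remark: the target has no stereocentre and no stereogenic double bond (it is achiral), so the compound as drawn is the only stereoisomer and no stereocontrol is required.

**Route**

Step 1
Reactants: 1 11-bromoundecanoic acid; 2 triphenylphosphine
Product: 3 (10-carboxydecyl)triphenylphosphonium bromide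
Conditions: PPh3 (1.05 equiv), MeCN, reflux, 48 h; trituration with Et2O
Reagents that add atoms: triphenylphosphine (2), c1ccc(cc1)P(c1ccccc1)c1ccccc1
Why: SN2 quaternisation of the unhindered primary bromide by PPh3 (phosphonium salt formation) should proceed cleanly in the presence of the free acid, and the salt should be purified by trituration.

Step 2
Reactants: 3 (10-carboxydecyl)triphenylphosphonium bromide (1.2 equiv); 4 3,5-dimethoxybenzaldehyde
Product: 6 12-(3,5-dimethoxyphenyl)dodec-11-enoic acid (Z/E mixture), via sodium carboxylate phosphorus ylide 5 (not isolated)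
Conditions: NaHMDS (2.2 equiv per 3), THF, 0 °C; then 4, 0 °C → rt; 1 M HCl work-up
Reagents that add atoms: none
Why: Wittig olefination in which the first equivalent of base forms the carboxylate and the second the non-stabilised ylide, which should condense with the non-enolisable aryl aldehyde; the Z/E ratio is of no consequence because the alkene is saturated in step 3, and acid–base extraction should remove the phosphine oxide.

Step 3
Reactants: 6 12-(3,5-dimethoxyphenyl)dodec-11-enoic acid
Product: 7 12-(3,5-dimethoxyphenyl)dodecanoic acid
Conditions: H2 (1 atm), 10% Pd/C, EtOAc, rt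
Reagents that add atoms: none
Why: Heterogeneous catalytic hydrogenation should saturate the disubstituted styrenyl alkene, while the aryl methyl ethers and the acid are inert and no benzylic C–O bond is present to be hydrogenolysed.

Step 4
Reactants: 7 12-(3,5-dimethoxyphenyl)dodecanoic acid; 8 N-hydroxyphthalimide
Product: 9 1,3-dioxoisoindolin-2-yl 12-(3,5-dimethoxyphenyl)dodecanoate
Conditions: N-hydroxyphthalimide (1.05 equiv), DIC (1.1 equiv), DMAP (10 mol %), CH2Cl2, rt
Reagents that add atoms: N-hydroxyphthalimide (8), ON1C(=O)c2ccccc2C1=O
Why: Carbodiimide-mediated (Steglich-type) esterification should convert the acid into its bench-stable redox-active N-acyloxyphthalimide, which is purified by filtration of the urea and a short silica column.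

Step 5
Reactants: 10 6-oxoheptanoic acid; 8 N-hydroxyphthalimide
Product: 11 1,3-dioxoisoindolin-2-yl 6-oxoheptanoate
Conditions: N-hydroxyphthalimide (1.05 equiv), DIC (1.1 equiv), DMAP (10 mol %), CH2Cl2, rt
Reagents that add atoms: N-hydroxyphthalimide (8), ON1C(=O)c2ccccc2C1=O
Why: The same Steglich-type esterification should activate the commercial keto acid as its redox-active ester, the dialkyl ketone being inert to DIC/DMAP.

Step 6
Reactants: 9 1,3-dioxoisoindolin-2-yl 12-(3,5-dimethoxyphenyl)dodecanoate (1 equiv); 11 1,3-dioxoisoindolin-2-yl 6-oxoheptanoate (3 equiv)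
Product: 12 17-(3,5-dimethoxyphenyl)heptadecan-2-one
Conditions: NiCl2·6H2O (20 mol %), terpyridine-type tridentate N-ligand (20 mol %), AgNO3 (0.3 equiv), Mg(+)/RVC(−), undivided cell, NMP, constant current, rt
Reagents that add atoms: none
Why: At the silver-nanoparticle-coated cathode the nickel catalyst mediates single-electron reduction of both N-acyloxyphthalimides, each of which fragments to phthalimide anion, CO2 and an unstabilised primary alkyl radical; a low-valent alkyl–nickel species captures the second radical and the resulting dialkyl-Ni(III) reductively eliminates the C11'–C12' CH2–CH2 bond, while magnesium is oxidised at the sacrificial anode. The closest known reaction type is the Ni-electrocatalytic doubly decarboxylative C(sp3)–C(sp3) cross-coupling of two different primary alkyl redox-active esters, a reductive counterpart of the mixed Kolbe electrolysis. No ring is closed and no stereocentre is created, so neither a mode of closure nor a stereocontrol element is involved. The selectivity needed is cross- over homo-coupling, secured statistically by the three-fold excess of the cheap keto ester 11, so that the valuable arylundecyl radical is channelled into 12 and the by-products (dodecane-2,11-dione from 11 and the symmetrical C22 diaryl alkane from 9) differ strongly from 12 in polarity and size and should separate on silica. Chemoselectivity rests on the substrate: both radical centres are primary and remote from functionality (the carbonyl offers no favourable 1,5-hydrogen shift or β-scission and the arene is eleven carbons away), the dialkyl ketone is reduced only at far more negative potential than the redox-active esters, and the reductive regime with a sacrificial anode spares the oxidation-prone 1,3-dimethoxyarene that an anodic Kolbe coupling would endanger.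

Step 7
Reactants: 12 17-(3,5-dimethoxyphenyl)heptadecan-2-one
Product: 14 hansfordiol B, 5-(16-oxoheptadecyl)benzene-1,3-diol, via bis(dibromoboryl) aryl ether 13 (not isolated)
Conditions: BBr3 (4 equiv), CH2Cl2, −78 °C → 0 °C; then H2O / aq. NaHCO3
Reagents that add atoms: none
Why: Lewis-acid ether cleavage, in which BBr3 complexes each aryl methyl ether oxygen and bromide removes the methyl group by SN2 to give aryloxydibromoboranes that hydrolyse on work-up; the unactivated dialkyl ketone should only bind one extra equivalent of BBr3 reversibly at low temperature.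

**Compound list**
1 | 11-bromoundecanoic acid | OC(=O)CCCCCCCCCCBr | starting material
2 | triphenylphosphine | c1ccc(cc1)P(c1ccccc1)c1ccccc1 | starting material
3 | (10-carboxydecyl)triphenylphosphonium bromide | OC(=O)CCCCCCCCCC[P+](c1ccccc1)(c1ccccc1)c1ccccc1.[Br-] | intermediate
4 | 3,5-dimethoxybenzaldehyde | COc1cc(C=O)cc(OC)c1 | starting material
5 | sodium 11-(triphenylphosphoranylidene)undecanoate (carboxylate ylide) | [Na+].[O-]C(=O)CCCCCCCCCC=P(c1ccccc1)(c1ccccc1)c1ccccc1 | intermediate (not isolated)
6 | 12-(3,5-dimethoxyphenyl)dodec-11-enoic acid (Z/E mixture, geometry not controlled) | OC(=O)CCCCCCCCCC=Cc1cc(OC)cc(OC)c1 | intermediate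
7 | 12-(3,5-dimethoxyphenyl)dodecanoic acid | OC(=O)CCCCCCCCCCCc1cc(OC)cc(OC)c1 | intermediate
8 | N-hydroxyphthalimide | ON1C(=O)c2ccccc2C1=O | starting material
9 | 1,3-dioxoisoindolin-2-yl 12-(3,5-dimethoxyphenyl)dodecanoate | O=C(CCCCCCCCCCCc1cc(OC)cc(OC)c1)ON2C(=O)c3ccccc3C2=O | intermediate
10 | 6-oxoheptanoic acid | CC(=O)CCCCC(=O)O | starting material
11 | 1,3-dioxoisoindolin-2-yl 6-oxoheptanoate | CC(=O)CCCCC(=O)ON1C(=O)c2ccccc2C1=O | intermediate
12 | 17-(3,5-dimethoxyphenyl)heptadecan-2-one | CC(=O)CCCCCCCCCCCCCCCc1cc(OC)cc(OC)c1 | intermediate
13 | 17-[3,5-bis(dibromoboryloxy)phenyl]heptadecan-2-one | CC(=O)CCCCCCCCCCCCCCCc1cc(OB(Br)Br)cc(OB(Br)Br)c1 | intermediate (not isolated)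
14 | hansfordiol B, 5-(16-oxoheptadecyl)benzene-1,3-diol (achiral) | CC(=O)CCCCCCCCCCCCCCCc1cc(O)cc(O)c1 | target

**Step count and risks**
Total steps: 7. Longest linear sequence: 6 (steps 1, 2, 3, 4, 6, 7); step 5 is a one-step side branch.

Steps most likely to fail:

1. Step 6. The alkyl radicals or alkyl–nickel species may be reduced to alkanes before coupling, homodimerisation may dominate despite the excess of 11, or the redox-active esters may be over-reduced or hydrolysed. The fallback abandons the decarboxylative coupling for a polar copper-catalysed Grignard coupling that forms the neighbouring C12'–C13' bond. It sets out from 7 and returns at 12. Acid 7 is reduced with LiAlH4 (THF, 0 °C → rt) to 12-(3,5-dimethoxyphenyl)dodecan-1-ol F1. An Appel reaction (CBr4, PPh3, CH2Cl2, 0 °C) should then give 1-(12-bromododecyl)-3,5-dimethoxybenzene F2. Commercial 2-(3-chloropropyl)-2-methyl-1,3-dioxolane (CC1(CCCCl)OCCO1) is converted with Mg turnings (THF, reflux) into [3-(2-methyl-1,3-dioxolan-2-yl)propyl]magnesium chloride F3. This is coupled with F2 under Li2CuCl4 catalysis (THF, −20 → 0 °C) to give 2-[15-(3,5-dimethoxyphenyl)pentadecyl]-2-methyl-1,3-dioxolane F4. Hydrolysis of the ketal (1 M HCl, THF, rt) should deliver 12.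

2. Step 7. The Lewis acid may enolise the methyl ketone, leading to aldol self-condensation or α-bromination, or cleavage may stop at the mono-methyl ether. The fallback replaces the methyl ethers by benzyl ethers, which are removed under neutral conditions. It sets out from 3 and returns at 14. Ylide 5, generated from 3 as in step 2, is condensed with commercial 3,5-bis(benzyloxy)benzaldehyde (O=Cc1cc(OCc2ccccc2)cc(OCc2ccccc2)c1) to give 12-[3,5-bis(benzyloxy)phenyl]dodec-11-enoic acid F5. Homogeneous hydrogenation (H2, RhCl(PPh3)3 cat., benzene/EtOH, rt) should saturate the alkene without debenzylation and give 12-[3,5-bis(benzyloxy)phenyl]dodecanoic acid F6. Esterification with 8 (DIC, DMAP, CH2Cl2) gives 1,3-dioxoisoindolin-2-yl 12-[3,5-bis(benzyloxy)phenyl]dodecanoate F7. Coupling with 11 under the conditions of step 6 should give 17-[3,5-bis(benzyloxy)phenyl]heptadecan-2-one F8. Hydrogenolysis (H2, Pd/C, EtOAc, rt) should cleave both benzyl ethers and leave the dialkyl ketone untouched, giving 14.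

3. Step 2. The carboxylate ylide may form incompletely or stay poorly soluble, so that the olefination stalls. The fallback builds the same acid by a copper-catalysed sp3–sp3 Grignard coupling instead of olefination and hydrogenation. It sets out from 1 and returns at 7, bypassing steps 1–3. Acid 1 is deprotonated with t-BuMgCl (1 equiv, THF, −20 °C) to chloromagnesium 11-bromoundecanoate F9. Commercial 3,5-dimethoxybenzyl chloride (COc1cc(CCl)cc(OC)c1) is converted with Mg (THF, 0 °C, slow addition to limit Wurtz coupling) into (3,5-dimethoxybenzyl)magnesium chloride F10. F10 is added to F9 with Li2CuCl4 (cat.) in THF at −20 → 0 °C, and acidic work-up should give 7 directly.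

**Further compounds**
F1 | step 6 | 12-(3,5-dimethoxyphenyl)dodecan-1-ol | OCCCCCCCCCCCCc1cc(OC)cc(OC)c1
F2 | step 6 | 1-(12-bromododecyl)-3,5-dimethoxybenzene | BrCCCCCCCCCCCCc1cc(OC)cc(OC)c1
F3 | step 6 | [3-(2-methyl-1,3-dioxolan-2-yl)propyl]magnesium chloride | CC1(CCC[Mg]Cl)OCCO1
F4 | step 6 | 2-[15-(3,5-dimethoxyphenyl)pentadecyl]-2-methyl-1,3-dioxolane | CC1(CCCCCCCCCCCCCCCc2cc(OC)cc(OC)c2)OCCO1
F5 | step 7 | 12-[3,5-bis(benzyloxy)phenyl]dodec-11-enoic acid (Z/E mixture) | OC(=O)CCCCCCCCCC=Cc1cc(OCc2ccccc2)cc(OCc2ccccc2)c1
F6 | step 7 | 12-[3,5-bis(benzyloxy)phenyl]dodecanoic acid | OC(=O)CCCCCCCCCCCc1cc(OCc2ccccc2)cc(OCc2ccccc2)c1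
F7 | step 7 | 1,3-dioxoisoindolin-2-yl 12-[3,5-bis(benzyloxy)phenyl]dodecanoate | O=C(CCCCCCCCCCCc1cc(OCc2ccccc2)cc(OCc2ccccc2)c1)ON3C(=O)c4ccccc4C3=O
F8 | step 7 | 17-[3,5-bis(benzyloxy)phenyl]heptadecan-2-one | CC(=O)CCCCCCCCCCCCCCCc1cc(OCc2ccccc2)cc(OCc2ccccc2)c1
F9 | step 2 | chloromagnesium 11-bromoundecanoate | BrCCCCCCCCCCC(=O)O[Mg]Cl
F10 | step 2 | (3,5-dimethoxybenzyl)magnesium chloride | COc1cc(C[Mg]Cl)cc(OC)c1
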